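**Retrosynthetic overview**
1. Target 17 ⇐ 16 by global O-debenzylation. The lactone ring is the only ring made, closed by oxidation of the 3-hydroxypropyl chain of 13 onto the one free phenol, which fixes O1 next to the cinnamoyl group.
2. Enone of 13 ⇐ Claisen–Schmidt condensation of methyl ketone 10 with aldehyde 11.
3. CH(Ph)CH2CH2OH of 10 ⇐ vinyl group of 8 (hydroboration) ⇐ E-propenyl group of 7 (ethenolysis).
4. C4–C4a bond and the C4 stereocentre ⇐ aromatic Claisen rearrangement of aryl ether 5 with 1,3-chirality transfer (the C–O centre is traded for the C–C centre).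
5. 5 ⇐ cross-metathesis of 3 with styrene; 3 ⇐ Mitsunobu inversion of bought (S)-but-3-en-2-ol 2 by phenol 1.

Assumption: the stereocentre is read from the SMILES as 4R, and 1, 2, 4 and 11 are taken as catalogue compounds (2 as the single S enantiomer).

**Step 1**
Reactants: 1 1-[2,4-bis(benzyloxy)-6-hydroxyphenyl]ethan-1-one; 2 (2S)-but-3-en-2-ol
Product: 3 1-[2,4-bis(benzyloxy)-6-{[(2R)-but-3-en-2-yl]oxy}phenyl]ethan-1-one
Conditions: PPh3, DIAD, THF, 0 °C → rt
Reagents that add atoms: none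
Why: Mitsunobu etherification, in which the acidic phenol displaces the activated secondary alcohol by SN2 with inversion, so the bought (S) carbinol becomes the (R) aryl ether.

**Step 2**
Reactants: 3 1-[2,4-bis(benzyloxy)-6-{[(2R)-but-3-en-2-yl]oxy}phenyl]ethan-1-one; 4 styrene
Product: 5 1-[2,4-bis(benzyloxy)-6-{[(2R,3E)-4-phenylbut-3-en-2-yl]oxy}phenyl]ethan-1-one
Conditions: second-generation Grubbs catalyst RuCl2(=CHPh)(PCy3)(H2IMes) (5 mol %), styrene (4 equiv), CH2Cl2, 40 °C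
Reagents that add atoms: none
Why: Olefin cross-metathesis of the monosubstituted allylic ether with styrene gives the E-styryl ether under thermodynamic control and does not touch the allylic stereocentre.

**Step 3**
Reactants: 5 1-[2,4-bis(benzyloxy)-6-{[(2R,3E)-4-phenylbut-3-en-2-yl]oxy}phenyl]ethan-1-one
Product: 7 1-{4,6-bis(benzyloxy)-2-hydroxy-3-[(1R,2E)-1-phenylbut-2-en-1-yl]phenyl}ethan-1-one, via ortho-dienone 6 (not isolated)
Conditions: PhNEt2, 185 °C, sealed tube, argon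
Reagents that add atoms: none
Why: Aromatic Claisen rearrangement ([3,3]-sigmatropic) through a chair transition state with the methyl group and the E-phenyl group both equatorial, which moves the allyl unit suprafacially to the only free ortho carbon, converts the (R) C–O centre into the (R) C–aryl centre with an E-propenyl group, and ends with tautomerisation of dienone 6 to the phenol.

**Step 4**
Reactants: 7 1-{4,6-bis(benzyloxy)-2-hydroxy-3-[(1R,2E)-1-phenylbut-2-en-1-yl]phenyl}ethan-1-one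
Product: 8 1-{4,6-bis(benzyloxy)-2-hydroxy-3-[(1R)-1-phenylprop-2-en-1-yl]phenyl}ethan-1-one
Conditions: ethylene (3 bar), second-generation Hoveyda–Grubbs catalyst RuCl2(H2IMes)(=CH–C6H4-2-OiPr) (10 mol %), 1,4-benzoquinone (10 mol %), toluene, 60 °C
Reagents that add atoms: ethylene, C=C
Why: Ethenolysis (cross-metathesis with ethylene) trims the propenyl group to vinyl, driven by excess ethylene and loss of propene, while benzoquinone suppresses ruthenium hydride double-bond migration that would destroy the allylic stereocentre.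

**Step 5**
Reactants: 8 1-{4,6-bis(benzyloxy)-2-hydroxy-3-[(1R)-1-phenylprop-2-en-1-yl]phenyl}ethan-1-one
Product: 10 1-{4,6-bis(benzyloxy)-2-hydroxy-3-[(1R)-3-hydroxy-1-phenylpropyl]phenyl}ethan-1-one, via bis-boryl adduct 9 (not isolated)
Conditions: 9-BBN (2.5 equiv), THF, 0 °C → rt; then NaBO3·4H2O, H2O, rt
Reagents that add atoms: sodium perborate tetrahydrate, [Na+].[Na+].O[B-]1(O)OO[B-](O)(O)OO1
Why: Brown hydroboration–oxidation, in which bulky 9-BBN should add boron to the terminal carbon faster than it reduces the doubly ortho-substituted, electron-rich aryl ketone, and mild perborate replaces boron by OH without touching the stereocentre.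

**Step 6**
Reactants: 10 1-{4,6-bis(benzyloxy)-2-hydroxy-3-[(1R)-3-hydroxy-1-phenylpropyl]phenyl}ethan-1-one; 11 3,4-bis(benzyloxy)benzaldehyde
Product: 13 (2E)-1-{4,6-bis(benzyloxy)-2-hydroxy-3-[(1R)-3-hydroxy-1-phenylpropyl]phenyl}-3-[3,4-bis(benzyloxy)phenyl]prop-2-en-1-one, via aldol 12 (not isolated)
Conditions: KOH (50 % aq.), EtOH–THF, rt; then 1 M HCl, 0 °C
Reagents that add atoms: none
Why: Claisen–Schmidt (crossed aldol) condensation, in which the methyl ketone enolate adds to the non-enolisable aldehyde and aldol 12 loses water by E1cB to the E-enone, with the non-acidic diarylmethine centre untouched.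

**Step 7**
Reactants: 13 (2E)-1-{4,6-bis(benzyloxy)-2-hydroxy-3-[(1R)-3-hydroxy-1-phenylpropyl]phenyl}-3-[3,4-bis(benzyloxy)phenyl]prop-2-en-1-one
Product: 16 (4R)-5,7-bis(benzyloxy)-8-{(2E)-3-[3,4-bis(benzyloxy)phenyl]prop-2-enoyl}-4-phenyl-3,4-dihydro-2H-chromen-2-one, via aldehyde 14 (not isolated), via lactol 15 (not isolated)
Conditions: TEMPO (20 mol %), PhI(OAc)2 (2.5 equiv), CH2Cl2, rt
Reagents that add atoms: none
Why: TEMPO/PhI(OAc)2 oxidative lactonisation, in which the oxoammonium salt oxidises the primary alcohol to aldehyde 14, the only free phenol traps it as lactol 15, and a second oxidation gives the lactone on the oxygen next to the cinnamoyl group.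

**Step 8**
Reactants: 16 (4R)-5,7-bis(benzyloxy)-8-{(2E)-3-[3,4-bis(benzyloxy)phenyl]prop-2-enoyl}-4-phenyl-3,4-dihydro-2H-chromen-2-one
Product: 17 (4R)-8-[(2E)-3-(3,4-dihydroxyphenyl)prop-2-enoyl]-5,7-dihydroxy-4-phenyl-3,4-dihydro-2H-chromen-2-one
Conditions: BCl3 (8 equiv), C6HMe5 (12 equiv), CH2Cl2, −78 → −40 °C; then H2O
Reagents that add atoms: none
Why: Lewis-acid debenzylation with pentamethylbenzene as benzyl-cation scavenger cleaves the four aryl benzyl ethers at low temperature without reducing the enone, opening the lactone or C-benzylating the phloroglucinol ring.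

**Compound list**
1 | 1-[2,4-bis(benzyloxy)-6-hydroxyphenyl]ethan-1-one | CC(=O)c1c(O)cc(OCc2ccccc2)cc1OCc1ccccc1 | starting material
2 | (2S)-but-3-en-2-ol | C[C@H](O)C=C | starting material
3 | 1-[2,4-bis(benzyloxy)-6-{[(2R)-but-3-en-2-yl]oxy}phenyl]ethan-1-one | C[C@@H](Oc1cc(OCc2ccccc2)cc(OCc2ccccc2)c1C(C)=O)C=C | intermediate
4 | styrene | C=Cc1ccccc1 | starting material
5 | 1-[2,4-bis(benzyloxy)-6-{[(2R,3E)-4-phenylbut-3-en-2-yl]oxy}phenyl]ethan-1-one | C[C@@H](Oc1cc(OCc2ccccc2)cc(OCc2ccccc2)c1C(C)=O)/C=C/c1ccccc1 | intermediate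
6 | (6S)-2-acetyl-3,5-bis(benzyloxy)-6-[(1S,2E)-1-phenylbut-2-en-1-yl]cyclohexa-2,4-dien-1-one (ortho-dienone; the side-chain descriptor changes only because the priorities change) | C/C=C/[C@H](c1ccccc1)[C@@H]1C(=O)C(C(C)=O)=C(OCc2ccccc2)C=C1OCc1ccccc1 | intermediate
7 | 1-{4,6-bis(benzyloxy)-2-hydroxy-3-[(1R,2E)-1-phenylbut-2-en-1-yl]phenyl}ethan-1-one | C/C=C/[C@H](c1ccccc1)c1c(O)c(C(C)=O)c(OCc2ccccc2)cc1OCc1ccccc1 | intermediate
8 | 1-{4,6-bis(benzyloxy)-2-hydroxy-3-[(1R)-1-phenylprop-2-en-1-yl]phenyl}ethan-1-one | C=C[C@H](c1ccccc1)c1c(O)c(C(C)=O)c(OCc2ccccc2)cc1OCc1ccccc1 | intermediate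
9 | 1-{4,6-bis(benzyloxy)-2-[(9-borabicyclo[3.3.1]nonan-9-yl)oxy]-3-[(1R)-3-(9-borabicyclo[3.3.1]nonan-9-yl)-1-phenylpropyl]phenyl}ethan-1-one | C1CC2CCCC(C1)B2CC[C@H](c1ccccc1)c1c(OB2C3CCCC2CCC3)c(C(C)=O)c(OCc2ccccc2)cc1OCc1ccccc1 | intermediate
10 | 1-{4,6-bis(benzyloxy)-2-hydroxy-3-[(1R)-3-hydroxy-1-phenylpropyl]phenyl}ethan-1-one | OCC[C@H](c1ccccc1)c1c(O)c(C(C)=O)c(OCc2ccccc2)cc1OCc1ccccc1 | intermediate
11 | 3,4-bis(benzyloxy)benzaldehyde | O=Cc1ccc(OCc2ccccc2)c(OCc2ccccc2)c1 | starting material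
12 | 1-{4,6-bis(benzyloxy)-2-hydroxy-3-[(1R)-3-hydroxy-1-phenylpropyl]phenyl}-3-[3,4-bis(benzyloxy)phenyl]-3-hydroxypropan-1-one (both epimers at the new carbinol carbon) | OCC[C@H](c1ccccc1)c1c(O)c(C(=O)CC(O)c2ccc(OCc3ccccc3)c(OCc3ccccc3)c2)c(OCc2ccccc2)cc1OCc1ccccc1 | intermediate
13 | (2E)-1-{4,6-bis(benzyloxy)-2-hydroxy-3-[(1R)-3-hydroxy-1-phenylpropyl]phenyl}-3-[3,4-bis(benzyloxy)phenyl]prop-2-en-1-one | OCC[C@H](c1ccccc1)c1c(O)c(C(=O)/C=C/c2ccc(OCc3ccccc3)c(OCc3ccccc3)c2)c(OCc2ccccc2)cc1OCc1ccccc1 | intermediate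
14 | (3R)-3-{4,6-bis(benzyloxy)-3-[(2E)-3-(3,4-bis(benzyloxy)phenyl)prop-2-enoyl]-2-hydroxyphenyl}-3-phenylpropanal | O=CC[C@H](c1ccccc1)c1c(O)c(C(=O)/C=C/c2ccc(OCc3ccccc3)c(OCc3ccccc3)c2)c(OCc2ccccc2)cc1OCc1ccccc1 | intermediate
15 | (4R)-5,7-bis(benzyloxy)-8-[(2E)-3-(3,4-bis(benzyloxy)phenyl)prop-2-enoyl]-4-phenyl-3,4-dihydro-2H-chromen-2-ol (both C2 epimers) | OC1C[C@H](c2ccccc2)c2c(OCc3ccccc3)cc(OCc3ccccc3)c(C(=O)/C=C/c3ccc(OCc4ccccc4)c(OCc4ccccc4)c3)c2O1 | intermediate
16 | (4R)-5,7-bis(benzyloxy)-8-{(2E)-3-[3,4-bis(benzyloxy)phenyl]prop-2-enoyl}-4-phenyl-3,4-dihydro-2H-chromen-2-one | O=C1C[C@H](c2ccccc2)c2c(OCc3ccccc3)cc(OCc3ccccc3)c(C(=O)/C=C/c3ccc(OCc4ccccc4)c(OCc4ccccc4)c3)c2O1 | intermediate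
17 | (4R)-8-[(2E)-3-(3,4-dihydroxyphenyl)prop-2-enoyl]-5,7-dihydroxy-4-phenyl-3,4-dihydro-2H-chromen-2-one | O=C1C[C@H](c2ccccc2)c2c(O)cc(O)c(C(=O)/C=C/c3ccc(O)c(O)c3)c2O1 | target

**Totals**
Total step count: 8. Longest linear sequence: 8 steps (1 → 17).

**Steps most likely to fail**

Step 3 (Claisen rearrangement). The ether carries a good leaving group (an acyl phenoxide) and a stabilised 1-methyl-3-phenylallyl unit. Ion-pair return or onward Cope migration to the carbon between the two benzyloxy groups would cost enantiopurity or regiochemistry. Any Z-propenyl product from the axial-methyl chair has the opposite C4 configuration and must be removed before step 4, because both isomers converge on the same vinyl compound. The fallback sets out from 5 and takes the carbonyl out of conjugation: TBSOTf and Et3N in CH2Cl2 at 0 °C convert the methyl ketone into the silyl enol ether {[1-(2,4-bis(benzyloxy)-6-{[(2R,3E)-4-phenylbut-3-en-2-yl]oxy}phenyl)ethenyl]oxy}(tert-butyl)dimethylsilane F1. This more electron-rich ether, now with a poorer leaving group, is rearranged in mesitylene at about 155 °C to 3,5-bis(benzyloxy)-2-(1-{[tert-butyl(dimethyl)silyl]oxy}ethenyl)-6-[(1R,2E)-1-phenylbut-2-en-1-yl]phenol F2, and 1 M HCl in THF unmasks the ketone, coming back to the route at 7.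

Step 4 (ethenolysis). The internal alkene sits next to a diarylmethine carbon and may react slowly or isomerise into conjugation. The fallback sets out from 7 and replaces metathesis by cleavage and methylenation. OsO4 (cat.) with NaIO4 and 2,6-lutidine in dioxane–water cuts the propenyl group to the aldehyde, which rests as the five-membered lactol 1-[(3R)-4,6-bis(benzyloxy)-2-hydroxy-3-phenyl-2,3-dihydro-1-benzofuran-7-yl]ethan-1-one F3. This form shields the epimerisable centre. Non-basic, aldehyde-selective methylenation with Zn, CH2I2 and Ti(OiPr)4 in THF then gives the vinyl compound and comes back at 8.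

Step 7 (oxidative lactonisation). The substrate carries a free phenol and a 2′-hydroxychalcone, so flavanone closure or phenol oxidation could compete. The fallback sets out from 10 and closes the ring before the enone exists. TEMPO/PhI(OAc)2 in CH2Cl2 oxidises the diol to (4R)-8-acetyl-5,7-bis(benzyloxy)-4-phenyl-3,4-dihydro-2H-chromen-2-one F4. A Lewis-acid Claisen–Schmidt condensation with 11 (BF3·OEt2, dioxane, rt), which leaves the aryl ester intact where hydroxide would not, then comes back at 16.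

**Further compounds**
F1 | step 3 | {[1-(2,4-bis(benzyloxy)-6-{[(2R,3E)-4-phenylbut-3-en-2-yl]oxy}phenyl)ethenyl]oxy}(tert-butyl)dimethylsilane | C[C@@H](Oc1cc(OCc2ccccc2)cc(OCc2ccccc2)c1C(=C)O[Si](C)(C)C(C)(C)C)/C=C/c1ccccc1
F2 | step 3 | 3,5-bis(benzyloxy)-2-(1-{[tert-butyl(dimethyl)silyl]oxy}ethenyl)-6-[(1R,2E)-1-phenylbut-2-en-1-yl]phenol | C/C=C/[C@H](c1ccccc1)c1c(O)c(C(=C)O[Si](C)(C)C(C)(C)C)c(OCc2ccccc2)cc1OCc1ccccc1
F3 | step 4 | 1-[(3R)-4,6-bis(benzyloxy)-2-hydroxy-3-phenyl-2,3-dihydro-1-benzofuran-7-yl]ethan-1-one (both C2 epimers) | OC1Oc2c(C(C)=O)c(OCc3ccccc3)cc(OCc3ccccc3)c2[C@H]1c1ccccc1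
F4 | step 7 | (4R)-8-acetyl-5,7-bis(benzyloxy)-4-phenyl-3,4-dihydro-2H-chromen-2-one | O=C1C[C@H](c2ccccc2)c2c(OCc3ccccc3)cc(OCc3ccccc3)c(C(C)=O)c2O1
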